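The 2,3-dihydrofuran ring (O1, C2, C3, C3a, C7a) is read as the oxidative [3+2] adduct of a cyclic 1,3-dicarbonyl and an alkene. O1–C7a=C3a is the enol unit (O4, C4, C3) of the 4-hydroxy-2-pyranone that becomes the fused pyranone ring, and C2–C3 is the styryl C=C of a protected hispidin. In step 5, Mn(OAc)3 turns the hydroxypyranone into its C3 radical, which adds to the pyranone-bearing alkene carbon (C3–C3a bond). The benzylic cation formed on further oxidation is captured by the enol oxygen (O1–C2 bond), closing the trans ring. The radical precursor carries its later styryl group masked as a 2-aryl-2-hydroxyethyl chain, so only one alkene can react. The enantiomer is secured by resolution.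

Key step: step 5

Remark: no catalyst-controlled enantioselective variant of this annulation can be defended for a 1,2-disubstituted acceptor alkene, so the trans racemate is made and resolved; a racemate of fixed relative configuration is written as its two enantiomers joined by a dot.
Remark: 3,4-diacetoxycinnamic acid and 4-formylphenyl acetate are taken as catalogue compounds (each is otherwise one acetylation away from caffeic acid or 4-hydroxybenzaldehyde).

Step 1
Reactants: 1 (E)-3-(3,4-diacetoxyphenyl)prop-2-enoic acid; 2 2,2,6-trimethyl-4H-1,3-dioxin-4-one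
Product: 5 6-[(3E)-4-(3,4-diacetoxyphenyl)-2-oxobut-3-en-1-yl]-2,2-dimethyl-4H-1,3-dioxin-4-one, via acid chloride 3 (not isolated), via lithium dienolate 4 (not isolated)
Conditions: 1, (COCl)2, cat. DMF, CH2Cl2, 0 °C to rt, evaporate; 2 (2.2 equiv), LiN(SiMe3)2 (2.2 equiv), THF, −78 °C, then add 3; 1 M HCl quench
Reagents that add atoms: none
Why: Vinylogous Claisen condensation (γ-C-acylation) of the dioxinone lithium dienolate by the acid chloride made in situ with (COCl)2/DMF should give the β-keto-dioxinone, since at −78 °C the acid chloride is far more electrophilic than the aryl acetates and the second equivalent of dienolate only takes up the acidic proton of the product.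

Step 2
Reactants: 5 6-[(3E)-4-(3,4-diacetoxyphenyl)-2-oxobut-3-en-1-yl]-2,2-dimethyl-4H-1,3-dioxin-4-one
Product: 7 6-[(E)-2-(3,4-diacetoxyphenyl)ethenyl]-4-hydroxy-2H-pyran-2-one, via acylketene 6 (not isolated)
Conditions: toluene, 110 °C
Reagents that add atoms: none
Why: Thermal retro-hetero-Diels–Alder loss of acetone from the dioxinone unmasks an acylketene that is trapped by the enol oxygen of the remote ketone (acylketene lactonisation), which should give the 4-hydroxy-2-pyranone with the E-alkene untouched.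

Step 3
Reactants: 7 6-[(E)-2-(3,4-diacetoxyphenyl)ethenyl]-4-hydroxy-2H-pyran-2-one
Product: 8 6-[(E)-2-(3,4-diacetoxyphenyl)ethenyl]-2-oxo-2H-pyran-4-yl pivalate
Conditions: t-BuCOCl (1.1 equiv), Et3N (1.2 equiv), CH2Cl2, 0 °C
Reagents that add atoms: pivaloyl chloride, CC(C)(C)C(Cl)=O
Why: O-Acylation of the acidic enol (pKa about 5) with the hindered acid chloride should give the enol pivalate, which blocks this pyranone as a radical precursor and as a nucleophile in step 5 and does not migrate to C3 in the absence of DMAP.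

Step 4
Reactants: 9 4-hydroxy-6-methyl-2H-pyran-2-one (triacetic acid lactone); 10 4-formylphenyl acetate
Product: 12 6-[2-(4-acetoxyphenyl)-2-hydroxyethyl]-4-hydroxy-2H-pyran-2-one (racemic), via dilithium dianion 11 (not isolated)
Conditions: LiN(iPr)2 (2.2 equiv), THF, −78 to −40 °C; then 10, −78 °C; 1 M HCl quench
Reagents that add atoms: none
Why: Vinylogous aldol addition of the O,C-dianion of triacetic acid lactone, whose carbanion sits on the 6-methyl carbon, to the aldehyde should be faster at −78 °C than attack on the aryl acetate; the new carbinol centre is racemic and is removed in step 6.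

Step 5
Reactants: 8 6-[(E)-2-(3,4-diacetoxyphenyl)ethenyl]-2-oxo-2H-pyran-4-yl pivalate; 12 6-[2-(4-acetoxyphenyl)-2-hydroxyethyl]-4-hydroxy-2H-pyran-2-one
Product: 13 rac-(2S,3S)-6-[2-(4-acetoxyphenyl)-2-hydroxyethyl]-2-(3,4-diacetoxyphenyl)-3-[2-oxo-4-(pivaloyloxy)-2H-pyran-6-yl]-2,3-dihydro-4H-furo[3,2-c]pyran-4-one (trans, both carbinol epimers)
Conditions: 12 (1.5 equiv), Mn(OAc)3·2H2O (3 equiv), AcOH, 60 °C, argon
Reagents that add atoms: none
Why: Mn(OAc)3-mediated oxidative radical [3+2] annulation: the enolate of 12 bound to trivalent manganese is oxidised to the electrophilic C3 radical, which adds to the alkene of 8 at the carbon attached to the pyranone to give a benzylic radical; a second Mn(OAc)3 oxidises this to the benzylic cation, which the C4 enol oxygen traps. The closest known reaction type is the Mn(OAc)3- or (NH4)2Ce(NO3)6-mediated dihydrofuran synthesis from 4-hydroxycoumarins, 4-hydroxy-6-methyl-2-pyranone or dimedone and chalcones, cinnamates or cinnamamides, which gives trans-2-aryl-3-acyl-2,3-dihydrofurans. The one new ring, the dihydrofuran, closes by intermolecular radical C–C bond formation followed by five-membered capture of a free benzylic cation by the enol oxygen (radical–polar crossover), so the restriction on 5-endo-trig closure does not apply. C3 is formed without facial control (racemate, resolved in step 7), and C2 is set trans to the C3 pyranonyl group by substrate control, since the aryl group avoids eclipsing it in the cation capture and trans is also the more stable isomer. The step needs site selectivity, regioselectivity and O-selectivity: 12 has no styryl group and 8 has no oxidisable enol, the bulky electron-poor pivalate shields C3 and C5 of its pyranone, the acceptor pyranone polarises the alkene so that the electrophilic radical attacks the carbon next to it, and closure through the more nucleophilic C4 oxygen instead of the lactone carbonyl gives the furo[3,2-c]pyran-4-one.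

Step 6
Reactants: 13 rac-(2S,3S)-6-[2-(4-acetoxyphenyl)-2-hydroxyethyl]-2-(3,4-diacetoxyphenyl)-3-[2-oxo-4-(pivaloyloxy)-2H-pyran-6-yl]-2,3-dihydro-4H-furo[3,2-c]pyran-4-one
Product: 14 rac-(2S,3S)-6-[(E)-2-(4-acetoxyphenyl)ethenyl]-2-(3,4-diacetoxyphenyl)-3-[2-oxo-4-(pivaloyloxy)-2H-pyran-6-yl]-2,3-dihydro-4H-furo[3,2-c]pyran-4-one (trans)
Conditions: Burgess reagent (2 equiv), THF, 50 °C
Reagents that add atoms: none
Why: Burgess dehydration (sulfamate formation, then thermal syn-elimination of the acidic CH2 hydrogen next to C6 of the fused pyranone) should give the conjugated E-styryl group under non-acidic, non-nucleophilic conditions, merge both carbinol epimers into one racemate and leave C2 and C3 untouched.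

Step 7
Reactants: 14 rac-(2S,3S)-6-[(E)-2-(4-acetoxyphenyl)ethenyl]-2-(3,4-diacetoxyphenyl)-3-[2-oxo-4-(pivaloyloxy)-2H-pyran-6-yl]-2,3-dihydro-4H-furo[3,2-c]pyran-4-one
Product: 15 (2S,3S)-6-[(E)-2-(4-acetoxyphenyl)ethenyl]-2-(3,4-diacetoxyphenyl)-3-[2-oxo-4-(pivaloyloxy)-2H-pyran-6-yl]-2,3-dihydro-4H-furo[3,2-c]pyran-4-one
Conditions: preparative HPLC on immobilised amylose tris(3,5-dimethylphenylcarbamate), heptane/EtOAc/CH2Cl2, rt
Reagents that add atoms: none
Why: Resolution by preparative chromatography on a chiral stationary phase should separate the enantiomers of the fully acylated trans compound, which has no free phenol and so cannot equilibrate through a quinone methide; the (2S,3S) fraction is to be assigned by comparing its ECD curve with the calculated one (or by X-ray diffraction).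

Step 8
Reactants: 15 (2S,3S)-6-[(E)-2-(4-acetoxyphenyl)ethenyl]-2-(3,4-diacetoxyphenyl)-3-[2-oxo-4-(pivaloyloxy)-2H-pyran-6-yl]-2,3-dihydro-4H-furo[3,2-c]pyran-4-one
Product: 16 (2S,3S)-2-(3,4-dihydroxyphenyl)-3-(4-hydroxy-2-oxo-2H-pyran-6-yl)-6-[(E)-2-(4-hydroxyphenyl)ethenyl]-2,3-dihydro-4H-furo[3,2-c]pyran-4-one
Conditions: NH4OAc, MeOH/H2O (4:1), rt, argon; extraction at pH 3
Reagents that add atoms: none
Why: NH4OAc-promoted near-neutral solvolysis of phenolic acetates (ester hydrolysis) should also cleave the enol pivalate, a vinylogous mixed anhydride, while the buffered medium avoids phenoxide-driven opening of the O1–C2 bond, so that C2 and C3 keep their configuration.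

Compound list
1 | (E)-3-(3,4-diacetoxyphenyl)prop-2-enoic acid | CC(=O)Oc1ccc(/C=C/C(=O)O)cc1OC(C)=O | starting material
2 | 2,2,6-trimethyl-4H-1,3-dioxin-4-one | CC1=CC(=O)OC(C)(C)O1 | starting material
3 | (E)-3-(3,4-diacetoxyphenyl)prop-2-enoyl chloride | CC(=O)Oc1ccc(/C=C/C(Cl)=O)cc1OC(C)=O | intermediate (not isolated)
4 | lithium 2,2-dimethyl-6-methylidene-6H-1,3-dioxin-4-olate | [Li+].C=C1C=C([O-])OC(C)(C)O1 | intermediate (not isolated)
5 | 6-[(3E)-4-(3,4-diacetoxyphenyl)-2-oxobut-3-en-1-yl]-2,2-dimethyl-4H-1,3-dioxin-4-one | CC(=O)Oc1ccc(/C=C/C(=O)CC2=CC(=O)OC(C)(C)O2)cc1OC(C)=O | intermediate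
6 | (6E)-7-(3,4-diacetoxyphenyl)-3,5-dioxohepta-1,6-dien-1-one (acylketene) | O=C=CC(=O)CC(=O)/C=C/c1ccc(OC(C)=O)c(OC(C)=O)c1 | intermediate (not isolated)
7 | 6-[(E)-2-(3,4-diacetoxyphenyl)ethenyl]-4-hydroxy-2H-pyran-2-one | CC(=O)Oc1ccc(/C=C/c2cc(O)cc(=O)o2)cc1OC(C)=O | intermediate
8 | 6-[(E)-2-(3,4-diacetoxyphenyl)ethenyl]-2-oxo-2H-pyran-4-yl pivalate | CC(=O)Oc1ccc(/C=C/c2cc(OC(=O)C(C)(C)C)cc(=O)o2)cc1OC(C)=O | intermediate
9 | 4-hydroxy-6-methyl-2H-pyran-2-one | Cc1cc(O)cc(=O)o1 | starting material
10 | 4-formylphenyl acetate | CC(=O)Oc1ccc(C=O)cc1 | starting material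
11 | dilithium dianion of 9 (4-oxido-6-lithiomethyl form) | [Li+].[Li+].[CH2-]c1cc([O-])cc(=O)o1 | intermediate (not isolated)
12 | 6-[2-(4-acetoxyphenyl)-2-hydroxyethyl]-4-hydroxy-2H-pyran-2-one, racemic | CC(=O)Oc1ccc(C(O)Cc2cc(O)cc(=O)o2)cc1 | intermediate
13 | rac-(2S,3S)-6-[2-(4-acetoxyphenyl)-2-hydroxyethyl]-2-(3,4-diacetoxyphenyl)-3-[2-oxo-4-(pivaloyloxy)-2H-pyran-6-yl]-2,3-dihydro-4H-furo[3,2-c]pyran-4-one, trans racemate, both carbinol epimers | O=c1cc(OC(=O)C(C)(C)C)cc([C@H]2c3c(cc(CC(O)c4ccc(OC(C)=O)cc4)oc3=O)O[C@@H]2c2ccc(OC(C)=O)c(OC(C)=O)c2)o1.O=c1cc(OC(=O)C(C)(C)C)cc([C@@H]2c3c(cc(CC(O)c4ccc(OC(C)=O)cc4)oc3=O)O[C@H]2c2ccc(OC(C)=O)c(OC(C)=O)c2)o1 | intermediate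
14 | rac-(2S,3S)-6-[(E)-2-(4-acetoxyphenyl)ethenyl]-2-(3,4-diacetoxyphenyl)-3-[2-oxo-4-(pivaloyloxy)-2H-pyran-6-yl]-2,3-dihydro-4H-furo[3,2-c]pyran-4-one, trans racemate | O=c1cc(OC(=O)C(C)(C)C)cc([C@H]2c3c(cc(/C=C/c4ccc(OC(C)=O)cc4)oc3=O)O[C@@H]2c2ccc(OC(C)=O)c(OC(C)=O)c2)o1.O=c1cc(OC(=O)C(C)(C)C)cc([C@@H]2c3c(cc(/C=C/c4ccc(OC(C)=O)cc4)oc3=O)O[C@H]2c2ccc(OC(C)=O)c(OC(C)=O)c2)o1 | intermediate
15 | (2S,3S)-6-[(E)-2-(4-acetoxyphenyl)ethenyl]-2-(3,4-diacetoxyphenyl)-3-[2-oxo-4-(pivaloyloxy)-2H-pyran-6-yl]-2,3-dihydro-4H-furo[3,2-c]pyran-4-one | O=c1cc(OC(=O)C(C)(C)C)cc([C@H]2c3c(cc(/C=C/c4ccc(OC(C)=O)cc4)oc3=O)O[C@@H]2c2ccc(OC(C)=O)c(OC(C)=O)c2)o1 | intermediate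
16 | (2S,3S)-2-(3,4-dihydroxyphenyl)-3-(4-hydroxy-2-oxo-2H-pyran-6-yl)-6-[(E)-2-(4-hydroxyphenyl)ethenyl]-2,3-dihydro-4H-furo[3,2-c]pyran-4-one | O=c1cc(O)cc([C@H]2c3c(cc(/C=C/c4ccc(O)cc4)oc3=O)O[C@@H]2c2ccc(O)c(O)c2)o1 | target

Total step count: 8. Longest linear sequence: 7 steps (steps 1, 2, 3, 5, 6, 7, 8).

Steps most likely to fail:

Step 5. The electrophilic pyranonyl radical may be consumed by oxidative self-coupling and over-oxidation faster than it adds to the acceptor-substituted alkene, and the warm acidic oxidant may strip the pivalate or dehydrate the carbinol. The fallback forms the same two bonds without a stoichiometric oxidant or acid. It sets out from 12: PhI(OAc)2 in CH2Cl2 at 0 °C should give the phenyliodonium ylide F1. With 8 and catalytic Rh2(OAc)4 (dirhodium tetraacetate) in 1,2-dichloroethane at 60 °C, F1 should undergo the known carbenoid formal [3+2] cycloaddition of iodonium ylides of cyclic 1,3-dicarbonyls with alkenes, with loss of iodobenzene. The hindered carbinol is expected to compete poorly with the excess alkene. The fallback comes back to the route at 13.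

Step 6. Triethylamine released from the Burgess reagent may remove the acidic C3–H and open the dihydrofuran by β-elimination, or the sulfamate may be substituted instead of eliminated. The fallback makes the styryl group before the annulation. It sets out from 12: TsOH·H2O (cat.) in toluene at 80 °C should dehydrate the aldol to 4-[(E)-2-(4-hydroxy-2-oxo-2H-pyran-6-yl)ethenyl]phenyl acetate F2. The Mn(OAc)3 annulation of step 5 is then run with F2 as the limiting partner and 8 in five-fold excess, so that the alkene of 8 outcompetes the styryl group of F2 and of the product. The fallback comes back to the route directly at 14.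

Step 8. Once the para-hydroxyl of the C2 aryl group is free, reversible opening of the O1–C2 bond through a quinone methide, or enolisation at C3, may erode the enantiomeric purity during or after the deacylation. The fallback moves the resolution to the end, so that no reaction follows it. It sets out from racemic 14: the same NH4OAc solvolysis should give the racemic trans tetraphenol F3. F3 is then resolved by preparative HPLC on a reversed-phase chiral column with an acidic eluent, and the fallback comes back to the route at 16.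

Further compounds
F1 | step 5 | [6-[2-(4-acetoxyphenyl)-2-hydroxyethyl]-4-oxido-2-oxo-2H-pyran-3-yl](phenyl)iodonium, the phenyliodonium ylide of 12 (racemic carbinol) | CC(=O)Oc1ccc(C(O)Cc2cc([O-])c([I+]c3ccccc3)c(=O)o2)cc1
F2 | step 6 | 4-[(E)-2-(4-hydroxy-2-oxo-2H-pyran-6-yl)ethenyl]phenyl acetate | CC(=O)Oc1ccc(/C=C/c2cc(O)cc(=O)o2)cc1
F3 | step 8 | rac-(2S,3S)-2-(3,4-dihydroxyphenyl)-3-(4-hydroxy-2-oxo-2H-pyran-6-yl)-6-[(E)-2-(4-hydroxyphenyl)ethenyl]-2,3-dihydro-4H-furo[3,2-c]pyran-4-one, trans racemate | O=c1cc(O)cc([C@H]2c3c(cc(/C=C/c4ccc(O)cc4)oc3=O)O[C@@H]2c2ccc(O)c(O)c2)o1.O=c1cc(O)cc([C@@H]2c3c(cc(/C=C/c4ccc(O)cc4)oc3=O)O[C@H]2c2ccc(O)c(O)c2)o1
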